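## The problem

The target **12** is a flavone. Ring A (C4a to C8a) is fused to the pyranone ring C, which carries the 3-methoxy-4-prenyloxyphenyl ring B at C2 and a methoxy group at C3.

There is no stereocentre, and the prenyl double bond carries two identical methyl groups. Nothing has to be controlled in three dimensions, so the difficulty is regiochemical and chemoselective.

Ring A is fully differentiated: free hydroxyls at C5 and C7, hydrogen at C6 and methoxy at C8. This pattern cannot be put onto a symmetrical phloroglucinol without telling C6 from C8. Acid can also exchange it with the 6-methoxy pattern by opening and reclosing ring C (Wessely–Moser rearrangement).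

Three phenolic oxygens (C5, C7, C4') end in three different states. The one to be alkylated, C4', is less acidic than the C7 hydroxyl, so a late prenylation would go to the wrong oxygen.

The aryl prenyl ether excludes strong protic and Lewis acids, hydrogenolysis, electrophilic oxidants and long heating much above 120 °C. The usual demethylation and debenzylation tools are therefore not available at the end of the synthesis.

The feature that opens a way out is a match between ring A and two simple pieces. C8–C7–C6, with the C7 oxygen and the 8-methoxy group, is the γ,β,α-chain of methyl 4-methoxyacetoacetate **4**. C8a, C4a and C5 are the S,O-ketene acetal carbon, the α-carbon and the ester carbon of the 2-methylthio-4-pyranone-3-carboxylate **8**. Ring A can thus be grown onto a finished ring C, and the methoxy group lands at C8 because of which carbon of the dinucleophile bonds first.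

## Retrosynthesis

**C6–H from C6–CO2Me (12 to 11 to 10).** The first step backwards adds a carboxyl group at C6, leading to the acid **11** and its methyl ester **10**. Nothing is cut from the skeleton. The ester is the activating group that a carbon nucleophile at C6 needs. It is preferred to a removable group at C8 or to protected hydroxyls because its removal needs no reagent that the prenyl ether cannot stand. The acid in **11** lies between two hydroxyls and para to the ring oxygen, the pattern of a phloroglucinol carboxylic acid, which loses carbon dioxide by ipso-protonation on gentle warming. The forward reaction only has to hydrolyse a hindered, electron-rich ester without opening ring C.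

**C8–C8a and C5–C6 (10 to 8 and 4).** Cutting ring A at these two bonds divides **10** into the pyranone **8** and the keto ester **4**. The neighbouring cuts through ring C (O1–C2, C2–C3 or C4–C4a) all start from a pentasubstituted benzene in which C6 and C8, and the C5 and C7 hydroxyls, must be told apart by selective reactions. The chosen cut leaves no such choice: the methoxy-bearing terminal carbon of **4** bonds to C8a and the ester-bearing central carbon bonds to C5. Precursor **8** has one ring fewer, no free hydroxyl and no acidic hydrogen, and it already holds ring C, the 3-methoxy group and the prenylated ring B in final form. The forward reaction needs the dianion of **4** to attack first with its terminal carbon, and at the methylthio-bearing carbon of **8** and not at the ester, the ketone or the aryl-bearing ring carbon. The ring then closes by Dieckmann condensation of the open adduct **9**.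

**O1–C8a and the carbon–sulfur bonds (8 to 7 to 5 and 6).** In **8** the bond between the ring oxygen and the methylthio-bearing carbon is cut to give the ketene dithioacetal **7**. This is taken back to the 3,5-dioxo ester **5** and carbon disulfide **6**, which becomes C8a. The obvious neighbour, joining an aryl ketone enolate through carbon to a bis(methylthio)methylene malonate, gives a 4-methylthio-2-pyranone, in which carbonyl and thioether have changed places. Closing through the enol oxygen of the aryl ketone is what gives the 4-pyranone. **5** has a single active methylene. The forward step asks that **6** condense there and not at the methoxy-bearing methine, which has one hydrogen and cannot form a ketene dithioacetal. The enol oxygen must then displace one methylthio group.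

**C2–C3 (5 to 3 and 4).** The bond between the aryl ketone carbon (flavone C2) and the methoxy-bearing carbon (C3) of **5** is cut, giving the benzoate **3** and again **4**. A cut between C3 and C4 would need an ω-methoxyacetophenone and a malonyl electrophile, both of which have to be made, and a C-acylation of a ketone enolate. The chosen cut is an ester acylation at the γ-carbon of a β-keto ester dianion. It lets **4** serve twice: for C3–C4–C4a–C5 here and for C8–C7–C6 in the annulation. The forward step only asks that the electron-rich ester **3** be a good enough acceptor.

**O–prenyl (3 to 1 and 2).** The ether bond at the C4' oxygen is cut last in the analysis and formed first in the synthesis, from methyl vanillate **1** and prenyl bromide **2**. At that stage the molecule has one phenol, so no choice among the C5, C7 and C4' hydroxyls ever arises. The price is that every later step must be basic or neutral and run well below the temperature of an aromatic Claisen rearrangement. The sequence is built to meet that.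

## Roads not taken

**Alternative 1: intramolecular Wittig closure of C2=C3.**
- **Cut and key step.** Ring C is cut at the C2=C3 bond. The precursor is the aryl ester **A2**: the 3-methoxy-4-prenyloxybenzoyl group sits on the C8a oxygen and the C4 carbonyl carries an α-methoxy phosphorane. On heating, the ylide carbon attacks the ester carbonyl and the phosphine oxide is lost, giving the bis-silyl flavone **A1**. Fluoride would then free the target.
- **Merits.** The closure is thermal and neutral. The prenyl ether and the 3-methoxy group are in place. Ester olefination to chromones is an established ring closure, which is a closer precedent than the chosen key step can claim. The final desilylation is also gentler than a saponification.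
- **Weak points.** The ylide is ketone-stabilised, carries a methoxy group on the ylide carbon and sits next to a 2,6-disubstituted aryl ring. An olefination that is already slow with esters must therefore be forced in a crowded setting. **A2** needs the aroyl group on the hydroxyl next to the methoxy group while the other ortho oxygen is silylated. That is a selective differentiation on a pentasubstituted benzene ring, and an error leads into the 6-methoxy series. Acyl and silyl groups on neighbouring phenol oxygens also tend to migrate.
- **Comparison.** The chosen plan sets against the better precedent three things: no protecting group, the 8-methoxy position fixed by connectivity and not by phenol selectivity, and fewer operations from commercial materials.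

**Alternative 2: biomimetic Claisen folding of a masked polyketide.**
- **Cut and key step.** Ring A is cut at C4a–C8a, which opens it to the acyclic keto ester **A4** with the C5 oxygen held as a methyl enol ether. NaOMe generates the carbanion at C4a, which attacks the terminal ester carbon C8a. Loss of the alkoxy group and enolisation give ring A of the α-methoxychalcone **A3**.
- **Merits.** As in the chosen plan, the oxygen pattern of ring A follows from the chain and the 8-methoxy group cannot go astray. The closure is an intramolecular six-ring Claisen condensation of the classical polyketide kind. It does not depend on a first intermolecular attack at the right site, and in that respect it is probably more reliable than the chosen annulation.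
- **Weak points.** **A4** is a long chain with several acidic sites, so it is laborious to assemble and open to aldol and lactonisation side paths. **A3** is still far from the target. It needs oxidative closure of ring C, removal of the C5 methyl ether with a Lewis acid, hydrogenolysis of the benzyl ether (which stands in for the prenyl group because that group would not survive the Lewis acid), and then prenylation of the C4' hydroxyl beside the more acidic C7 hydroxyl. The last step requires yet another protecting group.
- **Comparison.** The chosen plan reaches the annulation with ring C, the 3-methoxy group and the prenyl ether already present, and ends one flask later.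

**Alternative 3: iodocyclisation of a 2-hydroxyaryl ynone.**
- **Cut and key step.** Ring C is cut at O1–C2, with iodine placed at C3. The precursor is the ynone **A6**. Iodine with NaHCO3 activates the alkyne, and the C8a phenol oxygen attacks the aryl-bearing alkyne carbon in a 6-endo-dig closure, giving the 3-iodoflavone **A5**.
- **Merits.** The ring closure is mild, regioselective for the six-membered ring, and better precedented than the key step chosen here. That is conceded without reserve.
- **Weak points.** **A5** has iodine where the target has methoxy, so a carbon–oxygen coupling must be run on a chromone that alkoxides open at C2. The three benzyl ethers are then removed by hydrogenolysis, and only afterwards can the prenyl group be attached, to the least acidic of three phenols. **A6** again rests on a pentasubstituted ring A whose oxygens must be differentiated beforehand.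
- **Comparison.** The chosen plan has a less tested key step. Against that it needs no protecting group, makes no late choice among phenols and brings in every oxygen substituent in its final form.

Key step: step 4

## Route

Remark on the chemistry: compounds **5**, **7** and **9** each carry one CH(OMe) centre next to carbonyl groups. It is racemic, enolises readily and disappears in the following ring formation, so these compounds are drawn as keto forms without configuration.

Step 1
Reactants: 1 methyl vanillate (methyl 4-hydroxy-3-methoxybenzoate); 2 prenyl bromide (1-bromo-3-methylbut-2-ene)
Product: 3 methyl 3-methoxy-4-(3-methylbut-2-enyloxy)benzoate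
Conditions: K2CO3 (1.5 equiv), acetone, 56 °C
Reagents that add atoms: none
Why: Williamson ether synthesis; the only phenol in the molecule is alkylated by SN2 displacement at the primary allylic carbon, and the ester is inert to carbonate in acetone.

Step 2
Reactants: 3 methyl 3-methoxy-4-(3-methylbut-2-enyloxy)benzoate; 4 methyl 4-methoxy-3-oxobutanoate (as its dianion, 2.2 equiv)
Product: 5 methyl 4-methoxy-5-[3-methoxy-4-(3-methylbut-2-enyloxy)phenyl]-3,5-dioxopentanoate
Conditions: 4, NaH, THF, 0 °C; n-BuLi, 0 °C; then 3, 0 °C → rt; 1 M aq. HCl, 0 °C
Reagents that add atoms: none
Why: Claisen condensation of an ester with a β-keto ester dianion, which reacts at its γ-carbon, the site deprotonated last; the second equivalent of dianion takes up the acidic proton of the product. Crude 5 should be kept cold and used at once, because 3,5-dioxo esters lactonise on standing or heating.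

Step 3
Reactants: 5 methyl 4-methoxy-5-[3-methoxy-4-(3-methylbut-2-enyloxy)phenyl]-3,5-dioxopentanoate; 6 carbon disulfide
Product: 8 methyl 5-methoxy-6-[3-methoxy-4-(3-methylbut-2-enyloxy)phenyl]-2-(methylsulfanyl)-4-oxo-4H-pyran-3-carboxylate, via ketene dithioacetal 7 (not isolated)
Conditions: K2CO3 (3 equiv), CS2 (1.5 equiv), DMF, 0 °C → rt; MeI (2.2 equiv), 0 °C → rt; then 50 °C
Reagents that add atoms: iodomethane, CI
Why: Ketene dithioacetal formation at the only CH2 flanked by two carbonyls (condensation with CS2, then double S-methylation), followed by intramolecular addition–elimination in which the enol oxygen of the aryl ketone displaces one methylthio group in a 6-endo-trig closure, as in the preparation of 2-methylthiochromones from 2-hydroxyaryl ketones. The methine between the two ketones has one hydrogen and cannot give a ketene dithioacetal, and MeI is added only after the dithiolate has formed so that sulfur is methylated before any enolate.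

Step 4
Reactants: 8 methyl 5-methoxy-6-[3-methoxy-4-(3-methylbut-2-enyloxy)phenyl]-2-(methylsulfanyl)-4-oxo-4H-pyran-3-carboxylate; 4 methyl 4-methoxy-3-oxobutanoate (as its dianion, 2.5 equiv)
Product: 10 methyl 5,7-dihydroxy-3,8-dimethoxy-2-[3-methoxy-4-(3-methylbut-2-enyloxy)phenyl]-4-oxo-4H-chromene-6-carboxylate, via pyranone keto ester adduct 9 (not isolated)
Conditions: 4, NaH, THF, 0 °C; n-BuLi, 0 °C; then 8, −78 °C → rt; 50 °C; 1 M aq. HCl, 0 °C
Reagents that add atoms: none
Why: The γ-carbanion of the dianion of 4, the more basic and nucleophilic of its two carbon sites, adds to C2 of pyranone 8 (flavone C8a), the one ring carbon that is β to both the ketone and the ester and bears a leaving group, and loss of the methylthio group gives adduct 9 (nucleophilic vinylic substitution by addition–elimination, forming C8–C8a). If the ring oxygen leaves first from the same tetrahedral intermediate, the enolate so formed can only re-close on that carbon with loss of the methylthio group, so both paths should lead to 9. The acidic C8–H of 9 consumes a further equivalent of dianion, which is why an excess is used; the β-keto ester enolate carbon (C6) then attacks the neighbouring pyranone ester in a 6-exo-trig Dieckmann condensation, forming C5–C6, and loss of the methoxy group and enolisation of the triketone give the 5,7-dihydroxy arene 10. The closest known reaction type is the [3+3] aromatic annulation of 1,3-dicarbonyl dianions with α-oxo ketene dithioacetals and β-methylthio alkylidene malonate-type acceptors, of which pyranone 8 is a cyclic member that has not itself been put through it. No stereocentre is formed, and the CH(OMe) centre of 9 is lost on aromatisation. The selectivities needed are γ- over α-attack of the dinucleophile, which follows from the charge distribution of the dianion, and attack at C8a over the aryl-bearing ring carbon, the ester and the C4 carbonyl, which is secured by the double activation and leaving group at C8a against a singly activated, methoxy-flanked carbon with an electron-rich aryl group and two vinylogous carbonyls of low electrophilicity. O-acylation to a fused 2-pyranone is reversible under the alkoxide set free, while C-acylation ends in an aromatic phenolate, so the carbocycle is the thermodynamic outcome. The two reacting arms are held cis on the C4a=C8a bond, and the basic medium leaves the prenyl ether and ring C untouched.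

Step 5
Reactants: 10 methyl 5,7-dihydroxy-3,8-dimethoxy-2-[3-methoxy-4-(3-methylbut-2-enyloxy)phenyl]-4-oxo-4H-chromene-6-carboxylate
Product: 12 5,7-dihydroxy-3,8-dimethoxy-2-[3-methoxy-4-(3-methylbut-2-enyloxy)phenyl]-4H-chromen-4-one (5,7-dihydroxy-3,8,3'-trimethoxy-4'-prenyloxyflavone), via chromone-6-carboxylic acid 11 (not isolated)
Conditions: 2 M aq. NaOH, MeOH, 60 °C, argon; then AcOH to pH 4, 70 °C
Reagents that add atoms: none
Why: Saponification, then protodecarboxylation of a 2,6-dihydroxybenzoic acid that is also para to the ring oxygen; ipso-protonation at C6 is assisted by three oxygen donors, as in the classical hydrolysis–decarboxylation of phloroglucinol carboxylates. As phenolates at C5 and C7, the flavone resists hydroxide attack at C2, and acetic acid at 70 °C is too weak and too cool to cleave or rearrange the prenyl ether.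

## Compound list

1 | methyl vanillate (methyl 4-hydroxy-3-methoxybenzoate) | COC(=O)c1ccc(O)c(OC)c1 | starting material
2 | prenyl bromide (1-bromo-3-methylbut-2-ene) | CC(C)=CCBr | starting material
3 | methyl 3-methoxy-4-(3-methylbut-2-enyloxy)benzoate | COC(=O)c1ccc(OCC=C(C)C)c(OC)c1 | intermediate
4 | methyl 4-methoxy-3-oxobutanoate (methyl 4-methoxyacetoacetate) | COCC(=O)CC(=O)OC | starting material
5 | methyl 4-methoxy-5-[3-methoxy-4-(3-methylbut-2-enyloxy)phenyl]-3,5-dioxopentanoate (racemic at C4, enolisable) | COC(=O)CC(=O)C(OC)C(=O)c1ccc(OCC=C(C)C)c(OC)c1 | intermediate
6 | carbon disulfide | S=C=S | starting material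
7 | methyl 2-[bis(methylsulfanyl)methylidene]-4-methoxy-5-[3-methoxy-4-(3-methylbut-2-enyloxy)phenyl]-3,5-dioxopentanoate (racemic, not isolated) | COC(=O)C(=C(SC)SC)C(=O)C(OC)C(=O)c1ccc(OCC=C(C)C)c(OC)c1 | intermediate
8 | methyl 5-methoxy-6-[3-methoxy-4-(3-methylbut-2-enyloxy)phenyl]-2-(methylsulfanyl)-4-oxo-4H-pyran-3-carboxylate | COC(=O)c1c(SC)oc(-c2ccc(OCC=C(C)C)c(OC)c2)c(OC)c1=O | intermediate
9 | methyl 2-(1,4-dimethoxy-2,4-dioxobutyl)-5-methoxy-6-[3-methoxy-4-(3-methylbut-2-enyloxy)phenyl]-4-oxo-4H-pyran-3-carboxylate (racemic, not isolated) | COC(=O)CC(=O)C(OC)c1oc(-c2ccc(OCC=C(C)C)c(OC)c2)c(OC)c(=O)c1C(=O)OC | intermediate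
10 | methyl 5,7-dihydroxy-3,8-dimethoxy-2-[3-methoxy-4-(3-methylbut-2-enyloxy)phenyl]-4-oxo-4H-chromene-6-carboxylate | COC(=O)c1c(O)c(OC)c2oc(-c3ccc(OCC=C(C)C)c(OC)c3)c(OC)c(=O)c2c1O | intermediate
11 | 5,7-dihydroxy-3,8-dimethoxy-2-[3-methoxy-4-(3-methylbut-2-enyloxy)phenyl]-4-oxo-4H-chromene-6-carboxylic acid (not isolated) | OC(=O)c1c(O)c(OC)c2oc(-c3ccc(OCC=C(C)C)c(OC)c3)c(OC)c(=O)c2c1O | intermediate
12 | 5,7-dihydroxy-3,8-dimethoxy-2-[3-methoxy-4-(3-methylbut-2-enyloxy)phenyl]-4H-chromen-4-one (5,7-dihydroxy-3,8,3'-trimethoxy-4'-prenyloxyflavone) | COc1cc(-c2oc3c(OC)c(O)cc(O)c3c(=O)c2OC)ccc1OCC=C(C)C | target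

## Step count and risks

Total steps: 5. Longest linear sequence: 5 steps (1 → 3 → 5 → 8 → 10 → 12); compound 4 enters twice, in steps 2 and 4.

**Step 4 (key step).**
- **What may go wrong.** The hard lithium dianion may add 1,2 to the C4 carbonyl, or acylate directly at the pyranone ester, which would start an annulation of the opposite orientation. The sequence may also stall at the stabilised anion of adduct 9 without Dieckmann closure.
- **Fallback.** The two bond formations would be separated and the dinucleophile made neutral and soft. The fallback sets out from 4 and 8 and comes back to the route at 9, isolated this time, and then 10.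
  - 4 would be silylated (Me3SiCl, NEt3) to methyl 4-methoxy-3-(trimethylsilyloxy)but-2-enoate F1.
  - F1 would be silylated again (LDA, Me3SiCl, −78 °C) to 1,4-dimethoxy-1,3-bis(trimethylsilyloxy)buta-1,3-diene F2. The double-bond geometry of F1 and F2 is not defined and is of no consequence.
  - F2 would be added to 8 with substoichiometric Me3SiOTf in CH2Cl2 at −78 °C. This is a vinylogous Mukaiyama–Michael addition of the terminal diene carbon to the silyloxypyrylium form of 8; loss of the methylthio group as its silyl sulfide restores the pyranone and gives 9. The low temperature and small amount of silyl triflate are meant to spare the prenyl ether.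
  - Isolated 9 would be closed to 10 with NaOMe in MeOH, a Claisen cyclisation of a polyketo ester.

**Step 2.**
- **What may go wrong.** Addition to the electron-rich 4-alkoxybenzoate may be slow, so that proton transfer from the product and self-condensation of the dianion outrun acylation and conversion stays incomplete.
- **Fallback.** From 3, MeNH(OMe)·HCl and i-PrMgCl in THF at −20 °C would give N-methoxy-3-methoxy-N-methyl-4-(3-methylbut-2-enyloxy)benzamide F3. Its chelated tetrahedral adduct with the dianion of 4 does not collapse until work-up, so no acidic product is present during the reaction. Acylation with F3 returns to the route at 5.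

**Step 3.**
- **What may go wrong.** The enolate between the two ketones may be methylated at carbon or oxygen in competition with ring closure. The tricarbonyl chain of 5 may also lactonise to a 4-hydroxy-2-pyranone before carbon disulfide is taken up.
- **Fallback.** The ring would be closed before any methylating agent is present. From 5, KOtBu (3 equiv) and CS2 in THF would give the dithio acid 2-(methoxycarbonyl)-4-methoxy-5-[3-methoxy-4-(3-methylbut-2-enyloxy)phenyl]-3,5-dioxopentanedithioic acid F4 as its salt, not isolated. Attack of the enol oxygen and loss of hydrosulfide would give methyl 4-hydroxy-5-methoxy-6-[3-methoxy-4-(3-methylbut-2-enyloxy)phenyl]-2-thioxo-2H-pyran-3-carboxylate F5. S-methylation of F5 (MeI, K2CO3, acetone) returns to the route at 8.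

**Step 5.**
- **What may go wrong.** Hydrolysis of an ester flanked by two phenolates may be slow, and the forcing alkali then needed may open ring C by hydroxide attack at C2 and cleave the resulting diketone.
- **Fallback.** The ester would be made fluoride-labile. The fallback sets out from 4 and 8 and comes back at 11.
  - 4 would be transesterified with 2-(trimethylsilyl)ethanol (toluene, reflux, removal of the alcohol set free) to 2-(trimethylsilyl)ethyl 4-methoxy-3-oxobutanoate F6.
  - The dianion of F6 would be annulated onto 8 as in step 4. The open adduct 2-(trimethylsilyl)ethyl 4-methoxy-4-[5-methoxy-3-(methoxycarbonyl)-6-[3-methoxy-4-(3-methylbut-2-enyloxy)phenyl]-4-oxo-4H-pyran-2-yl]-3-oxobutanoate F7 (not isolated) would close to 2-(trimethylsilyl)ethyl 5,7-dihydroxy-3,8-dimethoxy-2-[3-methoxy-4-(3-methylbut-2-enyloxy)phenyl]-4-oxo-4H-chromene-6-carboxylate F8.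
  - Bu4NF in THF would cleave F8 by attack at silicon, whatever the reactivity of the carbonyl, giving 11. This is decarboxylated to 12 by the buffered warming of step 5.

## Further compounds

F1 | step 4 | methyl 4-methoxy-3-(trimethylsilyloxy)but-2-enoate (mixture of double-bond isomers) | COCC(O[Si](C)(C)C)=CC(=O)OC
F2 | step 4 | 1,4-dimethoxy-1,3-bis(trimethylsilyloxy)buta-1,3-diene (mixture of double-bond isomers) | COC=C(O[Si](C)(C)C)C=C(OC)O[Si](C)(C)C
F3 | step 2 | N-methoxy-3-methoxy-N-methyl-4-(3-methylbut-2-enyloxy)benzamide | CON(C)C(=O)c1ccc(OCC=C(C)C)c(OC)c1
F4 | step 3 | 2-(methoxycarbonyl)-4-methoxy-5-[3-methoxy-4-(3-methylbut-2-enyloxy)phenyl]-3,5-dioxopentanedithioic acid (racemic, formed as its salt, not isolated) | COC(=O)C(C(=S)S)C(=O)C(OC)C(=O)c1ccc(OCC=C(C)C)c(OC)c1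
F5 | step 3 | methyl 4-hydroxy-5-methoxy-6-[3-methoxy-4-(3-methylbut-2-enyloxy)phenyl]-2-thioxo-2H-pyran-3-carboxylate | COC(=O)c1c(O)c(OC)c(-c2ccc(OCC=C(C)C)c(OC)c2)oc1=S
F6 | step 5 | 2-(trimethylsilyl)ethyl 4-methoxy-3-oxobutanoate | COCC(=O)CC(=O)OCC[Si](C)(C)C
F7 | step 5 | 2-(trimethylsilyl)ethyl 4-methoxy-4-[5-methoxy-3-(methoxycarbonyl)-6-[3-methoxy-4-(3-methylbut-2-enyloxy)phenyl]-4-oxo-4H-pyran-2-yl]-3-oxobutanoate (racemic, not isolated) | C[Si](C)(C)CCOC(=O)CC(=O)C(OC)c1oc(-c2ccc(OCC=C(C)C)c(OC)c2)c(OC)c(=O)c1C(=O)OC
F8 | step 5 | 2-(trimethylsilyl)ethyl 5,7-dihydroxy-3,8-dimethoxy-2-[3-methoxy-4-(3-methylbut-2-enyloxy)phenyl]-4-oxo-4H-chromene-6-carboxylate | C[Si](C)(C)CCOC(=O)c1c(O)c(OC)c2oc(-c3ccc(OCC=C(C)C)c(OC)c3)c(OC)c(=O)c2c1O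
A1 | alternative 1 | 5,7-bis(tert-butyldimethylsilyloxy)-3,8-dimethoxy-2-[3-methoxy-4-(3-methylbut-2-enyloxy)phenyl]chromen-4-one | COc1c(-c2ccc(OCC=C(C)C)c(OC)c2)oc2c(OC)c(O[Si](C)(C)C(C)(C)C)cc(O[Si](C)(C)C(C)(C)C)c2c1=O
A2 | alternative 1 | 3,5-bis(tert-butyldimethylsilyloxy)-2-methoxy-6-[2-methoxy-2-(triphenylphosphoranylidene)acetyl]phenyl 3-methoxy-4-(3-methylbut-2-enyloxy)benzoate | COC(C(=O)c1c(O[Si](C)(C)C(C)(C)C)cc(O[Si](C)(C)C(C)(C)C)c(OC)c1OC(=O)c1ccc(OCC=C(C)C)c(OC)c1)=P(c1ccccc1)(c1ccccc1)c1ccccc1
A3 | alternative 2 | (Z)-3-(4-benzyloxy-3-methoxyphenyl)-1-(2,4-dihydroxy-3,6-dimethoxyphenyl)-2-methoxyprop-2-en-1-one | COc1cc(O)c(OC)c(O)c1C(=O)/C(OC)=C/c1ccc(OCc2ccccc2)c(OC)c1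
A4 | alternative 2 | methyl (4E,8Z)-9-(4-benzyloxy-3-methoxyphenyl)-2,5,8-trimethoxy-3,7-dioxonona-4,8-dienoate (racemic at C2) | COC(=O)C(OC)C(=O)/C=C(/OC)CC(=O)/C(OC)=C/c1ccc(OCc2ccccc2)c(OC)c1
A5 | alternative 3 | 5,7-bis(benzyloxy)-2-(4-benzyloxy-3-methoxyphenyl)-3-iodo-8-methoxychromen-4-one | O=c1c(I)c(-c2ccc(OCc3ccccc3)c(OC)c2)oc2c(OC)c(OCc3ccccc3)cc(OCc3ccccc3)c12
A6 | alternative 3 | 1-[4,6-bis(benzyloxy)-2-hydroxy-3-methoxyphenyl]-3-(4-benzyloxy-3-methoxyphenyl)prop-2-yn-1-one | COc1cc(C#CC(=O)c2c(O)c(OC)c(OCc3ccccc3)cc2OCc2ccccc2)ccc1OCc1ccccc1
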